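## The problem

1. Locants used throughout: C1 = ring C=O; C2 = fully substituted oxirane carbon carrying the C15 chain (C1′–C12′); C3 = oxirane CH; C4 = CHOH; C5 = alkene carbon with the CH2OAc group (C7); C6 = alkene CH. The SMILES decodes as (2R,3R,4R), so the C4 hydroxyl and the oxirane oxygen lie on the same ring face.
2. The core is a 7-oxabicyclo[4.1.0]hept-3-en-2-one one oxygen atom above a hydroquinone. Any intermediate that has C1=O, C2=C3, C5=C6 and a C4–H at the same time tautomerises to the arene, so the two ring π-bonds cannot simply be oxidised one after the other.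
3. The three contiguous stereocentres include the quaternary C2, wedged between ketone and chain. C3 is tied to C2 by the oxirane, C4 must be cis to it, and nothing in the chain can help.
4. The chain holds three E-trisubstituted alkenes that are more nucleophilic than any carbonyl-conjugated ring alkene. Peracids, dioxiranes and halonium sources are therefore excluded once the chain is on, and the C2′=C3′ geometry must survive the joining.
5. Three hydroxyls must end differently (C7–OAc, free C4–OH, free allylic C12′–OH). Two are primary and allylic, and acetyl can migrate from C7–O to C4–O under base.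
6. The epoxy-enone does not tolerate strong base, soft nucleophiles or reducing metals.
7. Enabling feature: C2 and C5, the only ring carbons with carbon substituents, are 1,4-related, and the two oxygens lying between them (on C2/C3 and on C4) are cis. They can be read as the two atoms of one O2 molecule that added across C2/C5 of a cyclohexa-1,3-diene and then slipped inward onto C3 and C4. C1=O with its C6–H is placed to open the C4–C5 oxirane by β-elimination, which creates C5=C6 and C4–OH.
8. C1 is sp2 in the target and adjacent to C2, so it is free to carry a temporary stereocentre that steers that addition and is then erased.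

## Retrosynthesis

**18 ⇒ 17 (C12′–O).** The chain hydroxyl is removed first.
- The alternative is to carry a protected C12′–O from the start. That costs a separate chain synthesis and an orthogonal protecting group, and it puts two primary allylic alcohols in competition for the acetate.
- With this cut the chain is plain farnesyl, bought as 8, and only one primary OH exists when the acetate is placed.
- The forward step must hydroxylate the E-methyl of the terminal isopropylidene in the presence of the epoxy-enone.

**17 ⇒ 16 ⇒ 15 ⇒ 14 (retro-β-elimination, then C1=O back to C1H–O).** C5=C6 and C4–OH are re-read as a C4–C5 oxirane plus a C6–H (16). The ketone goes back to the alcohol 15 and its silyl ether 14.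
- Masking C5=C6 as a cycloadduct, or C1 as a ketal, only hides the hydroquinone problem.
- This cut removes it: no ring π-bond is left. It also turns the C4 carbinol into part of a second oxirane cis to the first.
- The forward reaction needs only an oxidation and a mild amine. The oxygen stays on C4, so its configuration is carried over.

**14 ⇒ 13 ⇒ 12 (four C–O bonds; key step).**
- Cutting C3–O and C4–O and joining the two oxygens gives the C2,C5-endoperoxide 13. Cutting C2–O and C5–O then gives the diene 12 and O2.
- Five stereocentres and two oxiranes collapse to one stereocentre (C1) and a flat diene.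
- The cis relation of the oxiranes, and hence of oxirane and C4–OH in 18, follows from the mechanism and needs no selection.
- The forward reaction must choose the face anti to the C1 substituent and must prefer the ring diene to the chain alkenes.

**12 ⇒ 11 ⇒ 10 ⇒ 7 + 9 (C2–C1′).**
- After acetate and ester adjustment, the C15 chain is cut from the C7 ring at the carbon that becomes the quaternary centre, while that carbon is still sp2.
- Joining at the sp3 stage would pit the nucleophile against the most hindered site.
- At the diene terminus an alkenyl triflate/allylstannane coupling has no steric or facial issue.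
- The forward step must keep the allyl unit linear and E.

**7 ⇒ 6 ⇒ 5 ⇒ 4 ⇒ 2 ⇒ 1 (ring from the chiral pool).**
- The dienyl triflate 7 is the enol derivative of the vinylogous β-keto ester 6.
- Shikimic acid 1 already holds all seven ring-fragment carbons: shikimate C5 → C1, C4 → C2, C3 → C3, C2 → C4, C1 → C5, C6 → C6, CO2H → C7.
- Its (5R)-carbinol has the configuration needed at C1.
- The cis C3/C4 diol is spent: the allylic C3–O is removed by hydrogenolysis of the carbonate 4 to give 5, and C4–OH is oxidised to give 6.
- No new stereocentre has to be made.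

**9 ⇒ 8.** The stannane comes from commercial farnesyl bromide by one displacement at CH2, leaving both alkenes untouched.

## Roads not taken

**Alternative 1: oxirane C–O bonds cut back to a quinone monoketal (the obvious plan).**
- An aryl-metal species and 8 give the phenol A1. PhI(OAc)2/MeOH dearomatises it to the monoketal A2.
- The forward key step is a reagent-controlled nucleophilic epoxidation to A3. Ketal hydrolysis gives the epoxyquinone A4, which is reduced at C4.
- The ketal necessarily sits on C4, the carbon that must be reduced. The route therefore passes through A4, where two ketones and then two hydride faces must be told apart.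
- Enantioselectivity rests wholly on an external reagent acting on an α-branched enone.
- Three stereocentres need three separate selectivity events. The chosen plan needs one facial choice and a mechanistic relay.
- A1, an arene with four different substituents, is no shorter to make than 12.

**Alternative 2: C2–C1′ cut at the sp3 stage.**
- An α-selective farnesyl metal (for example the barium reagent from 8) adds to the C2 ketone A5, which bears a C3 mesylate. The alkoxide then closes the oxirane.
- Closure needs the new C2–O anti to C3–OMs, so the chain must enter syn to the leaving group, against the polar Felkin–Anh and steric bias of the ring.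
- α/γ and E/Z fidelity of the allyl metal add a second risk.
- A5 already holds two stereocentres and a monoprotected 1,2-dione, so it is more complex than 12.

**Alternative 3: ring cut at C4–C5, acyclic assembly.**
- The oxirane is set on an open chain by titanium–tartrate epoxidation. The ring is closed by an intramolecular Nozaki–Hiyama–Kishi reaction of the epoxy aldehyde/iodoenone A6, which sets C4.
- This needs a geometrically pure trisubstituted alkene with two different carbon arms cis.
- It also needs a Z-iodoenone, and it exposes an α,β-epoxy ketone to Cr(II), which cleaves such oxiranes.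
- C4 would depend on an unpredictable ring-closing transition state.
- The sequence is linear, and every stereocentre is set separately.

Key step: step 10

Assumption: (−)-shikimic acid 1 and (2E,6E)-farnesyl bromide 8 are taken as purchased. Plain locants (C1–C7, C1′–C12′) and descriptors attached to them mean the target numbering. Locants inside compound names belong to the name.

## Steps

Step 1
Reactants: 1 (−)-shikimic acid
Product: 2 methyl shikimate
Conditions: MeOH, CSA (cat.), reflux
Reagents that add atoms: methanol CO
Why: Fischer esterification; no stereocentre is touched.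

Step 2
Reactants: 2 methyl shikimate
Product: 4 methyl 5-O-(tert-butyldimethylsilyl)-3,4-O-carbonylshikimate, via carbonate alcohol 3 (not isolated)
Conditions: CDI, DMF, 0 °C → rt; then TBSCl, rt
Reagents that add atoms: 1,1′-carbonyldiimidazole O=C(n1ccnc1)n1ccnc1; tert-butyldimethylsilyl chloride CC(C)(C)[Si](C)(C)Cl
Why: Cyclic carbonate formation followed by imidazole-mediated silylation; only the C3/C2 diol (shikimate O3/O4) is cis, so the cis-fused five-membered carbonate is the favoured product under imidazole-mediated acyl transfer, and the imidazole released serves as base for silylating the remaining C1–OH, the future steering group.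

Step 3
Reactants: 4 methyl 5-O-(tert-butyldimethylsilyl)-3,4-O-carbonylshikimate
Product: 5 methyl (4R,5R)-5-(tert-butyldimethylsilyloxy)-4-hydroxycyclohex-1-ene-1-carboxylate
Conditions: Pd2(dba)3·CHCl3 (cat.), n-Bu3P (cat.), HCO2H, Et3N, THF, rt
Reagents that add atoms: none
Why: Tsuji-type palladium/formate hydrogenolysis of an alkenyl cyclic carbonate: the allylic C3–O ionises, CO2 is lost and hydride passes from Pd to the π-allyl to give the homoallylic alcohol; delivery to the other allyl terminus would give an isomer that converges on the same dienolate in step 5, and C1 is not involved.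

Step 4
Reactants: 5 methyl (4R,5R)-5-(tert-butyldimethylsilyloxy)-4-hydroxycyclohex-1-ene-1-carboxylate
Product: 6 methyl (5R)-5-(tert-butyldimethylsilyloxy)-4-oxocyclohex-1-ene-1-carboxylate
Conditions: DMP, pyridine, CH2Cl2, 0 °C → rt
Reagents that add atoms: none
Why: Dess–Martin oxidation under buffered, near-neutral conditions, chosen so that the enolisable vinylogous β-keto ester neither epimerises at C1 nor aromatises; the crude ketone is taken on.

Step 5
Reactants: 6 methyl (5R)-5-(tert-butyldimethylsilyloxy)-4-oxocyclohex-1-ene-1-carboxylate
Product: 7 methyl (5R)-5-(tert-butyldimethylsilyloxy)-4-(trifluoromethylsulfonyloxy)cyclohexa-1,3-diene-1-carboxylate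
Conditions: KHMDS, THF, −78 °C; then PhNTf2, −78 → 0 °C
Reagents that add atoms: N-phenylbis(trifluoromethanesulfonimide) O=S(=O)(N(c1ccccc1)S(=O)(=O)C(F)(F)F)C(F)(F)F
Why: Enol triflate formation; C3–H is α to the ketone and γ to the enoate, hence far more acidic than C1–H, so one equivalent of base gives only the extended dienolate, which is triflated on oxygen, and C1 keeps its configuration.

Step 6
Reactants: 8 (2E,6E)-farnesyl bromide
Product: 9 tributyl[(2E,6E)-farnesyl]stannane
Conditions: n-Bu3SnH, LDA, THF, 0 °C; then 8, −78 °C
Reagents that add atoms: tributyltin hydride CCCC[SnH](CCCC)CCCC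
Why: SN2 displacement of a primary allylic bromide by a stannyl anion at low temperature; attack occurs at the unhindered CH2 and leaves both alkene geometries untouched.

Step 7
Reactants: 7 methyl (5R)-5-(tert-butyldimethylsilyloxy)-4-(trifluoromethylsulfonyloxy)cyclohexa-1,3-diene-1-carboxylate; 9 tributyl[(2E,6E)-farnesyl]stannane
Product: 10 methyl (5R)-5-(tert-butyldimethylsilyloxy)-4-[(2E,6E)-farnesyl]cyclohexa-1,3-diene-1-carboxylate
Conditions: Pd2(dba)3 (cat.), AsPh3 (cat.), LiCl, NMP, rt
Reagents that add atoms: none
Why: Stille coupling of an alkenyl triflate with an allylstannane; reductive elimination at the less substituted allyl terminus should give the linear E product, the electron-poor dienyl triflate adds readily to Pd(0), and β-elimination of C1–OTBS from the alkenyl-Pd species would need a six-membered allene.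

Step 8
Reactants: 10 methyl (5R)-5-(tert-butyldimethylsilyloxy)-4-[(2E,6E)-farnesyl]cyclohexa-1,3-diene-1-carboxylate
Product: 11 [(5R)-5-(tert-butyldimethylsilyloxy)-4-[(2E,6E)-farnesyl]cyclohexa-1,3-dien-1-yl]methanol
Conditions: DIBAL-H, CH2Cl2, −78 °C
Reagents that add atoms: none
Why: 1,2-Reduction of a dienoate with DIBAL-H; it raises the diene HOMO for step 10, and neutral work-up with base-washed silica keeps the acid-labile arene-hydrate ether from losing silanol.

Step 9
Reactants: 11 [(5R)-5-(tert-butyldimethylsilyloxy)-4-[(2E,6E)-farnesyl]cyclohexa-1,3-dien-1-yl]methanol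
Product: 12 [(5R)-5-(tert-butyldimethylsilyloxy)-4-[(2E,6E)-farnesyl]cyclohexa-1,3-dien-1-yl]methyl acetate
Conditions: Ac2O, pyridine, DMAP (cat.), CH2Cl2, 0 °C
Reagents that add atoms: acetic anhydride CC(=O)OC(C)=O
Why: Acetylation of the only free hydroxyl in the molecule, so the C7 acetate is placed without any selectivity question.

Step 10
Reactants: 12 [(5R)-5-(tert-butyldimethylsilyloxy)-4-[(2E,6E)-farnesyl]cyclohexa-1,3-dien-1-yl]methyl acetate
Product: 14 syn-bis-epoxide (1R,2R,3R,4S,5S) with C2–C3 and C4–C5 oxiranes cis to each other and anti to C1–OTBS, via endoperoxide 13 (not isolated)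
Conditions: O2, TPP (cat.), visible light, CH2Cl2 (trace pyridine), −78 °C; then solvent change to toluene, 110 °C
Reagents that add atoms: dioxygen O=O
Why: Type II photooxygenation followed by thermal endoperoxide-to-bis-epoxide isomerisation, the reaction pair known from α-terpinene (ascaridole, then isoascaridole). Singlet oxygen adds suprafacially in a [4π+2π] mode across C2/C5 of the s-cis-locked diene and closes the 1,2-dioxane ring of 13. C2 and C5 are set in this event by C1: A(1,2) strain with the C2 chain pushes OTBS pseudoaxial, where it covers one face right at the C2 terminus, so O2 should enter anti. On heating the O–O bond breaks and each oxygen closes a 3-exo bond onto the alkene carbon next to it (O on C2 to C3, O on C5 to C4), a spin-paired reorganisation of O•/C=C/•O that forms both oxiranes. C3 and C4 are set by the tether, because each oxygen can only reach the face it already occupies, so the oxiranes are necessarily cis to each other and anti to OTBS. The chemoselectivity needed is ring diene over three chain alkenes: 1,4-dialkylcyclohexa-1,3-dienes are among the fastest singlet-oxygen acceptors, whereas trisubstituted alkenes react only by the slower ene mode, and low temperature with irradiation stopped at consumption of 12 limits chain exposure. The bridgeheads carry no hydrogen, so base-induced Kornblum–DeLaMare cleavage is excluded, and the trace of pyridine keeps acid away from the arene-hydrate ether.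

Step 11
Reactants: 14 syn-bis-epoxide silyl ether
Product: 15 syn-bis-epoxy alcohol (C1–OH free, anti to both oxiranes)
Conditions: HF·pyridine, pyridine, THF, 0 °C → rt
Reagents that add atoms: none
Why: Fluoride-driven desilylation under buffered, non-basic conditions, the usual way to free a secondary TBS ether next to a quaternary carbon in the presence of trisubstituted oxiranes and esters; no alkoxide is formed, so Payne rearrangement and acetyl migration have no entry.

Step 12
Reactants: 15 syn-bis-epoxy alcohol
Product: 17 12′-deoxy target (2R,3R,4R)-epoxyquinol acetate with a farnesyl chain, via bis-epoxy ketone 16 (not isolated)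
Conditions: DMP, pyridine, CH2Cl2, 0 °C; then Et3N, 0 °C → rt
Reagents that add atoms: none
Why: Dess–Martin oxidation, then E1cB isomerisation of a β,γ-epoxy ketone to a γ-hydroxy enone: the amine removes C6–H and the C5–O bond breaks while the oxygen stays on C4 with its configuration, giving C5=C6 and C4–OH cis to the oxirane; a cis epoxy alcohol cannot undergo Payne rearrangement, and the C1 stereocentre is erased after doing its work.

Step 13
Reactants: 17 12′-deoxy target
Product: 18 target CNP0336169.1
Conditions: SeO2 (cat.), t-BuOOH, salicylic acid (cat.), CH2Cl2, 0 °C, to partial conversion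
Reagents that add atoms: selenium dioxide O=[Se]=O (oxygen carrier, catalytic); tert-butyl hydroperoxide CC(C)(C)OO (stoichiometric oxygen source)
Why: Catalytic SeO2/t-BuOOH allylic hydroxylation (ene reaction, then [2,3]-shift), which in polyprenyl chains prefers the terminal isopropylidene and its E-methyl, giving the (E)-allylic alcohol; the enone alkene is too electron-poor to react, and 17 left at partial conversion can be resubmitted.

## Compound list

1 | (−)-shikimic acid, (3R,4S,5R) | C1[C@H]([C@@H]([C@@H](C=C1C(=O)O)O)O)O | starting material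
2 | methyl shikimate | C1[C@H]([C@@H]([C@@H](C=C1C(=O)OC)O)O)O | intermediate
3 | methyl 3,4-O-carbonylshikimate (C5–OH free; configuration as in 1) | C1[C@H]([C@H]2[C@@H](C=C1C(=O)OC)OC(=O)O2)O | intermediate
4 | methyl 5-O-(tert-butyldimethylsilyl)-3,4-O-carbonylshikimate | C1[C@H]([C@H]2[C@@H](C=C1C(=O)OC)OC(=O)O2)O[Si](C)(C)C(C)(C)C | intermediate
5 | methyl (4R,5R)-5-(tert-butyldimethylsilyloxy)-4-hydroxycyclohex-1-ene-1-carboxylate | C1[C@H]([C@@H](CC=C1C(=O)OC)O)O[Si](C)(C)C(C)(C)C | intermediate
6 | methyl (5R)-5-(tert-butyldimethylsilyloxy)-4-oxocyclohex-1-ene-1-carboxylate | C1[C@H](C(=O)CC=C1C(=O)OC)O[Si](C)(C)C(C)(C)C | intermediate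
7 | methyl (5R)-5-(tert-butyldimethylsilyloxy)-4-(trifluoromethylsulfonyloxy)cyclohexa-1,3-diene-1-carboxylate | C1[C@H](C(OS(=O)(=O)C(F)(F)F)=CC=C1C(=O)OC)O[Si](C)(C)C(C)(C)C | intermediate
8 | (2E,6E)-farnesyl bromide | BrC/C=C(\C)CC/C=C(\C)CCC=C(C)C | starting material
9 | tributyl[(2E,6E)-farnesyl]stannane | CCCC[Sn](CCCC)(CCCC)C/C=C(\C)CC/C=C(\C)CCC=C(C)C | intermediate
10 | methyl (5R)-5-(tert-butyldimethylsilyloxy)-4-[(2E,6E)-farnesyl]cyclohexa-1,3-diene-1-carboxylate | C1[C@H](C(C/C=C(\C)CC/C=C(\C)CCC=C(C)C)=CC=C1C(=O)OC)O[Si](C)(C)C(C)(C)C | intermediate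
11 | [(5R)-5-(tert-butyldimethylsilyloxy)-4-[(2E,6E)-farnesyl]cyclohexa-1,3-dien-1-yl]methanol | C1[C@H](C(C/C=C(\C)CC/C=C(\C)CCC=C(C)C)=CC=C1CO)O[Si](C)(C)C(C)(C)C | intermediate
12 | [(5R)-5-(tert-butyldimethylsilyloxy)-4-[(2E,6E)-farnesyl]cyclohexa-1,3-dien-1-yl]methyl acetate | C1[C@H](C(C/C=C(\C)CC/C=C(\C)CCC=C(C)C)=CC=C1COC(C)=O)O[Si](C)(C)C(C)(C)C | intermediate
13 | C2,C5-endoperoxide (1R,2R,5R): 2,3-dioxabicyclo[2.2.2]oct-5-ene, peroxide bridge anti to C1–OTBS, farnesyl and CH2OAc on the bridgeheads | C1[C@@H](O[Si](C)(C)C(C)(C)C)[C@@]2(C/C=C(\C)CC/C=C(\C)CCC=C(C)C)C=C[C@]1(COC(C)=O)OO2 | intermediate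
14 | syn-bis-epoxide silyl ether (1R,2R,3R,4S,5S): C2–C3 and C4–C5 oxiranes cis to each other, anti to C1–OTBS | C1[C@@H](O[Si](C)(C)C(C)(C)C)[C@]2(C/C=C(\C)CC/C=C(\C)CCC=C(C)C)O[C@@H]2[C@@H]3O[C@]13COC(C)=O | intermediate
15 | syn-bis-epoxy alcohol (1R,2S,3R,4S,5S; same spatial arrangement as 14, C1–OH free) | C1[C@@H](O)[C@]2(C/C=C(\C)CC/C=C(\C)CCC=C(C)C)O[C@@H]2[C@@H]3O[C@]13COC(C)=O | intermediate
16 | syn-bis-epoxy ketone (2R,3R,4S,5S) | C1C(=O)[C@]2(C/C=C(\C)CC/C=C(\C)CCC=C(C)C)O[C@@H]2[C@@H]3O[C@]13COC(C)=O | intermediate
17 | 12′-deoxy target: (2R,3R,4R)-2,3-epoxy-4-hydroxy-5-(acetoxymethyl)-2-[(2E,6E)-farnesyl]cyclohex-5-en-1-one | CC(=O)OCC1=CC(=O)[C@]2(C/C=C(\C)CC/C=C(\C)CCC=C(C)C)O[C@@H]2[C@@H]1O | intermediate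
18 | target CNP0336169.1: (2R,3R,4R)-2,3-epoxy-4-hydroxy-5-(acetoxymethyl)-2-[(2E,6E,10E)-12-hydroxyfarnesyl]cyclohex-5-en-1-one | CC(=O)OCC1=CC(=O)[C@]2(C/C=C(\C)CC/C=C(\C)CC/C=C(\C)CO)O[C@@H]2[C@@H]1O | target

## Step count and least certain steps

Total step count: 13. Longest linear sequence: 12 (1 → 18 through steps 1–5 and 7–13). Step 6 is a one-step branch from 8.

**Step 10 (key step).**
- The most likely failure is ene oxygenation of the chain alkenes running alongside the [4+2] addition. The allylic C1–O and C7–O substituents lower the reactivity of the ring diene, while three trisubstituted alkenes add up as competitors.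
- Second, in the thermolysis, β-scission of the C2–O radical with loss of the allyl-stabilised chain could compete if the diradical does not collapse at once.
- Third, leakage of O2 to the face syn to OTBS would erode the enantiomeric series.
- The fallback sets out from 12 and comes back at 14. The two oxygens are delivered one at a time by reagents whose selectivity does not rest on alkene nucleophilicity.
- A Jacobsen–Katsuki (salen)Mn epoxidation favours conjugated over isolated alkenes. With the catalyst enantiomer matched to the face anti to OTBS, it should give the C2–C3 vinyl oxirane F1.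
- K2CO3/MeOH then frees the allylic alcohol F2.
- A Sharpless epoxidation follows (Ti(OiPr)4, L-(+)-DET, t-BuOOH; the tartrate is chosen by analogy with its sense of induction on 2-substituted allyl alcohols). It touches only C4=C5 next to the hydroxyl and gives the syn-bis-epoxy primary alcohol F3. Acetylation returns 14.

**Step 13.**
- Hydroxylation at the internal allylic positions and over-oxidation to the enal are the likely losses. The usual borohydride rescue of the enal is barred by the ring enone.
- The fallback sets out from 14 and comes back at 18. The same SeO2/t-BuOOH oxidation is run on 14, where a NaBH4 work-up is allowed, to give the 12′-alcohol F4.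
- TBDPSCl/imidazole gives the 12′-silyl ether F5. HF·pyridine removes the more labile TBS group to give the C1 alcohol F6.
- DMP and then Et3N give the protected epoxyquinol F7, and TBAF/AcOH releases 18.

**Step 7.**
- Loss of regiochemical (α versus γ) and E/Z integrity of the allyl unit at the (π-allyl)(alkenyl)Pd stage is possible. Slow transmetalation would leave time for decay of the sensitive dienyl triflate.
- The fallback sets out from 7 and comes back at 10 by reversing the polarity. Me3SnSnMe3, Pd(PPh3)4 and LiCl convert 7 into the dienylstannane F8.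
- F8 is coupled with the allylic bromide 8 under ligand-free Pd(0). This is the alkenylstannane/allyl halide variant, known to join at the primary terminus with retention of the allyl geometry.

**Step 11.**
- Acid-promoted opening of the tertiary C5–O bond, assisted by the neighbouring acetate carbonyl, may accompany slow cleavage of the hindered silyl ether.
- The fallback sets out from 13, now isolated, and comes back at 17 through 16. Here the silyl group is removed before any oxirane exists.
- HF·pyridine gives the hydroxy endoperoxide F9, and DMP gives the keto endoperoxide F10 (kept free of base).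
- Thermolysis in toluene gives 16, which Et3N converts into 17.

**Step 2.**
- Acylation at C1–OH (shikimate O5), or closure to the trans-fused carbonate, would scramble the diol differentiation.
- The fallback sets out from 2 and comes back at 4 by the thermodynamically secure ketal detour.
- 2,2-Dimethoxypropane/CSA gives the acetonide F11, and TBSCl/imidazole gives its silyl ether F12.
- Aqueous acetic acid gives the diol F13, and CDI closes the carbonate 4.

## Further compounds

F1 | step 10 | C2–C3 vinyl oxirane of 12 (oxygen anti to C1–OTBS) | C1[C@@H](O[Si](C)(C)C(C)(C)C)[C@]2(C/C=C(\C)CC/C=C(\C)CCC=C(C)C)O[C@@H]2C=C1COC(C)=O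
F2 | step 10 | allylic alcohol from F1 (C7–OH free) | C1[C@@H](O[Si](C)(C)C(C)(C)C)[C@]2(C/C=C(\C)CC/C=C(\C)CCC=C(C)C)O[C@@H]2C=C1CO
F3 | step 10 | syn-bis-epoxy primary alcohol (14 without acetyl) | C1[C@@H](O[Si](C)(C)C(C)(C)C)[C@]2(C/C=C(\C)CC/C=C(\C)CCC=C(C)C)O[C@@H]2[C@@H]3O[C@]13CO
F4 | step 13 | (10′E)-12′-hydroxy derivative of 14 | C1[C@@H](O[Si](C)(C)C(C)(C)C)[C@]2(C/C=C(\C)CC/C=C(\C)CC/C=C(\C)CO)O[C@@H]2[C@@H]3O[C@]13COC(C)=O
F5 | step 13 | 12′-O-TBDPS ether of F4 | C1[C@@H](O[Si](C)(C)C(C)(C)C)[C@]2(C/C=C(\C)CC/C=C(\C)CC/C=C(\C)CO[Si](c4ccccc4)(c5ccccc5)C(C)(C)C)O[C@@H]2[C@@H]3O[C@]13COC(C)=O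
F6 | step 13 | C1 alcohol from F5 | C1[C@@H](O)[C@]2(C/C=C(\C)CC/C=C(\C)CC/C=C(\C)CO[Si](c4ccccc4)(c5ccccc5)C(C)(C)C)O[C@@H]2[C@@H]3O[C@]13COC(C)=O
F7 | step 13 | 12′-O-TBDPS ether of 18 | CC(=O)OCC1=CC(=O)[C@]2(C/C=C(\C)CC/C=C(\C)CC/C=C(\C)CO[Si](c3ccccc3)(c4ccccc4)C(C)(C)C)O[C@@H]2[C@@H]1O
F8 | step 7 | methyl (5R)-5-(tert-butyldimethylsilyloxy)-4-(trimethylstannyl)cyclohexa-1,3-diene-1-carboxylate | C1[C@H](C([Sn](C)(C)C)=CC=C1C(=O)OC)O[Si](C)(C)C(C)(C)C
F9 | step 11 | C1-hydroxy endoperoxide (13 without TBS) | C1[C@@H](O)[C@@]2(C/C=C(\C)CC/C=C(\C)CCC=C(C)C)C=C[C@]1(COC(C)=O)OO2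
F10 | step 11 | C1-keto endoperoxide | C1C(=O)[C@@]2(C/C=C(\C)CC/C=C(\C)CCC=C(C)C)C=C[C@]1(COC(C)=O)OO2
F11 | step 2 | methyl 3,4-O-isopropylideneshikimate | C1[C@H]([C@H]2[C@@H](C=C1C(=O)OC)OC(C)(C)O2)O
F12 | step 2 | methyl 5-O-(tert-butyldimethylsilyl)-3,4-O-isopropylideneshikimate | C1[C@H]([C@H]2[C@@H](C=C1C(=O)OC)OC(C)(C)O2)O[Si](C)(C)C(C)(C)C
F13 | step 2 | methyl 5-O-(tert-butyldimethylsilyl)shikimate (3,4-diol) | C1[C@H]([C@@H]([C@@H](C=C1C(=O)OC)O)O)O[Si](C)(C)C(C)(C)C
A1 | alternative 1 | 2-[(2E,6E)-farnesyl]-4-methoxy-5-(tert-butyldimethylsilyloxymethyl)phenol | COc1cc(C/C=C(\C)CC/C=C(\C)CCC=C(C)C)c(O)cc1CO[Si](C)(C)C(C)(C)C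
A2 | alternative 1 | 2-farnesyl-4,4-dimethoxy-5-(tert-butyldimethylsilyloxymethyl)cyclohexa-2,5-dien-1-one | COC1(OC)C=C(C/C=C(\C)CC/C=C(\C)CCC=C(C)C)C(=O)C=C1CO[Si](C)(C)C(C)(C)C
A3 | alternative 1 | (2R,3S)-2,3-epoxide of A2 | COC1(OC)[C@H]2O[C@@]2(C/C=C(\C)CC/C=C(\C)CCC=C(C)C)C(=O)C=C1CO[Si](C)(C)C(C)(C)C
A4 | alternative 1 | 2,3-epoxy-2-farnesyl-5-(tert-butyldimethylsilyloxymethyl)-1,4-benzoquinone | O=C1C=C(CO[Si](C)(C)C(C)(C)C)C(=O)[C@H]2O[C@@]12C/C=C(\C)CC/C=C(\C)CCC=C(C)C
A5 | alternative 2 | C2 ketone with C1 dimethyl ketal, C3 mesylate (trans to C4–OTBS) and C5 silyloxymethyl group | COC1(OC)C=C(CO[Si](C)(C)C(C)(C)C)[C@@H](O[Si](C)(C)C(C)(C)C)[C@H](OS(C)(=O)=O)C1=O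
A6 | alternative 3 | acyclic epoxy aldehyde (Z)-iodoenone (C4 aldehyde, C2–C3 oxirane, C5 vinyl iodide) | O=C[C@H]1O[C@@]1(C/C=C(\C)CC/C=C(\C)CCC=C(C)C)C(=O)/C=C(\I)COC(C)=O
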